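**Assumption:** the SMILES decodes to the (2S,3S,4S,5S), all-trans isomer. I number the THF so that C2 carries the 3,4-dimethoxyphenyl group and C5 carries the 3,4,5-trimethoxyphenyl group.

## Retrosynthetic overview
1. Target 10 comes from its C2-epimer mixture 9 by Lewis-acid benzylic equilibration, so C2 is set thermodynamically and only C3, C4 and C5 need kinetic control.
2. The THF ring (the only ring formed) is closed at C2–C3 by 5-exo-trig cyclisation of an α-alkoxybenzyl (2-oxa-5-hexenyl) radical. The terminal =CH2 becomes the C3 methyl.
3. The radical precursor, O,S-acetal 8, comes from homoallylic alcohol 3 and α-chlorosulfide 7 by C–O bond formation under basic conditions.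
4. Alcohol 3 comes from 3,4,5-trimethoxybenzaldehyde by anti-selective asymmetric crotylboration, which is the only source of absolute configuration (C5 and C4).
5. Deliberately avoided: aldol/lactone → aryl addition → oxocarbenium reduction, and 1,4-diketone or 1,4-diol cyclodehydration.

## Route

**Step 1**
Reactants: 1, 3,4,5-trimethoxybenzaldehyde; 2, trans-2-butene
Product: 3, (1S,2S)-2-methyl-1-(3,4,5-trimethoxyphenyl)but-3-en-1-ol (anti)
Conditions: 2, n-BuLi, KOt-Bu, THF, −78 → −45 °C; (−)-Ipc2BOMe [from (+)-α-pinene], −78 °C; BF3·OEt2; 1, −78 °C; then NaOH, H2O2
Reagents that add atoms: trans-2-butene (2), C/C=C/C (delivers the crotyl C4H7 unit)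
Why: In this Brown asymmetric crotylboration the (E)-crotylborane reacts through a closed Zimmerman–Traxler chair, so E-geometry gives the anti relationship and the (+)-α-pinene-derived Ipc ligands direct attack to the Si face of the aryl aldehyde, giving (1S,2S), the future C5 and C4.

**Step 2**
Reactants: 4, 3,4-dimethoxybenzyl alcohol; 5, diphenyl disulfide
Product: 6, 3,4-dimethoxybenzyl phenyl sulfide
Conditions: PhSSPh, n-Bu3P, THF, 0 °C → rt
Reagents that add atoms: diphenyl disulfide (5), c1ccc(SSc2ccccc2)cc1 (delivers SPh)
Why: In this Mukaiyama–Hata thioetherification thiolate displaces the alkoxyphosphonium by SN2 under neutral conditions, which avoids acid-induced self-condensation of the veratryl alcohol.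

**Step 3**
Reactants: 6
Product: 7, chloro(3,4-dimethoxyphenyl)methyl phenyl sulfide (racemic, not isolated)
Conditions: NCS (1.0 equiv), PhH, 0 °C → rt, 1 h; filter off succinimide; use at once
Reagents that add atoms: N-chlorosuccinimide, O=C1CCC(=O)N1Cl (delivers Cl)
Why: This Pummerer-type α-chlorination of a benzyl sulfide (chlorosulfonium → thionium → α-chlorosulfide) is selective because sulfur is far more nucleophilic toward NCS than the arene ring.

**Step 4**
Reactants: 3; 7
Product: 8, (3,4-dimethoxyphenyl)(phenylthio)methyl (1S,2S)-2-methyl-1-(3,4,5-trimethoxyphenyl)but-3-en-1-yl ether (about 1:1 at the acetal carbon)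
Conditions: i-Pr2NEt (2 equiv), 4 Å MS, CH2Cl2, −20 °C → rt; purify on Et3N-deactivated SiO2
Reagents that add atoms: none (only 3 and 7)
Why: This SN1-type O-alkylation captures the aryl-stabilised thionium ion from 7, leaves the carbinol C–O bond untouched so both stereocentres persist, and under base never forms a homoallyl oxocarbenium ion, so Prins and 2-oxonia-Cope scrambling are avoided, while the acetal configuration is irrelevant because that carbon becomes the radical.

**Step 5 (key step)**
Reactants: 8
Product: 9, (3S,4S,5S)-2-(3,4-dimethoxyphenyl)-3,4-dimethyl-5-(3,4,5-trimethoxyphenyl)tetrahydrofuran, as a mixture of C2 epimers (2R = 2,3-cis; 2S = target)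
Conditions: n-Bu3SnH (1.5 equiv) and AIBN (0.2 equiv) added by syringe pump over 8 h, degassed PhH (0.01 M), 80 °C; KF work-up
Reagents that add atoms: none (Bu3SnH delivers only H)
Why: Proposed new method: Bu3Sn• abstracts SPh from the weak benzylic/anomeric C–S bond to give an α-alkoxy-3,4-dimethoxybenzyl (2-oxa-5-hexenyl) radical, which closes 5-exo-trig onto the vinyl group through a Beckwith–Houk chair with the C5 aryl and C4 methyl both pseudo-equatorial (the 3,5-cis and 4,5-trans preferences reinforce each other, so the new C3 centre is S and the methyls are trans), and the resulting primary radical takes H from Bu3SnH to become the C3 methyl; the benzylic radical cyclises more slowly than an alkyl radical, but Bu3SnH also reduces it roughly 100 times more slowly (about 10^4–10^5 versus 10^6–10^7 M⁻¹ s⁻¹), so high dilution favours closure and fast quenching of the primary radical makes closure irreversible; the closest known chemistry is the tin-hydride cyclisation of alkoxymethyl and α-alkoxy-α-ester radicals, generated from O,Se- or O,S-acetals of homoallylic alcohols, to 3-methyltetrahydrofurans; C2 forms unselectively and is corrected in step 6.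

**Step 6**
Reactants: 9
Product: 10, 5-methoxygalbelgin, (2S,3S,4S,5S)-2-(3,4-dimethoxyphenyl)-3,4-dimethyl-5-(3,4,5-trimethoxyphenyl)tetrahydrofuran
Conditions: BF3·OEt2 (1.5 equiv), CH2Cl2, −20 → 0 °C, 1–2 h; sat. NaHCO3
Reagents that add atoms: none
Why: In this Lewis-acid benzylic epimerisation BF3 reversibly ionises the C2–O bond to a p-methoxy-stabilised (quinone-methide-like) cation that recloses under thermodynamic control with the aryl trans to the C3 methyl, so both epimers converge on the all-trans isomer while C3 and C4 are not involved and C5 already sits in its preferred trans arrangement.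

**Where each stereocentre is set:**
- C5 and C4 are set by reagent control in step 1.
- C3 is set by substrate control in step 5.
- C2 is set by thermodynamic control in step 6.
- No protecting groups are used.

## Compound list
| No. | Name | SMILES | Role |
|---|---|---|---|
| 1 | 3,4,5-trimethoxybenzaldehyde | COc1cc(C=O)cc(OC)c1OC | starting material |
| 2 | trans-2-butene | C/C=C/C | starting material |
| 3 | (1S,2S)-2-methyl-1-(3,4,5-trimethoxyphenyl)but-3-en-1-ol | O[C@H](c1cc(OC)c(OC)c(OC)c1)[C@@H](C)C=C | intermediate |
| 4 | 3,4-dimethoxybenzyl alcohol | COc1ccc(CO)cc1OC | starting material |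
| 5 | diphenyl disulfide | c1ccc(SSc2ccccc2)cc1 | starting material |
| 6 | 3,4-dimethoxybenzyl phenyl sulfide | COc1ccc(CSc2ccccc2)cc1OC | intermediate |
| 7 | chloro(3,4-dimethoxyphenyl)methyl phenyl sulfide (racemic) | COc1ccc(C(Cl)Sc2ccccc2)cc1OC | intermediate |
| 8 | O,S-acetal (epimers at the acetal carbon) | COc1ccc(C(Sc2ccccc2)O[C@H](c2cc(OC)c(OC)c(OC)c2)[C@@H](C)C=C)cc1OC | intermediate |
| 9 | (3S,4S,5S)-THF, C2 epimers | COc1ccc(C2O[C@H](c3cc(OC)c(OC)c(OC)c3)[C@@H](C)[C@@H]2C)cc1OC | intermediate |
| 10 | 5-methoxygalbelgin (2S,3S,4S,5S) | COc1ccc([C@H]2O[C@H](c3cc(OC)c(OC)c(OC)c3)[C@@H](C)[C@@H]2C)cc1OC | target |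

## Summary
**Total steps:** 6.

**Longest linear sequence:** 5 steps (4 → 6 → 7 → 8 → 9 → 10). It is 4 steps from aldehyde 1, and steps 3 and 4 are telescoped in practice.

**Steps most likely to fail, each with a fallback that changes the approach:**

1. **Step 5, radical ring closure.**
   - Risks: premature reduction of the stabilised radical, β-scission to veratraldehyde plus a benzylic radical, or 6-endo leakage.
   - Fallback: give up the radical C2–C3 closure and form that bond with titanium. Acylate 3 with 3,4-dimethoxybenzoyl chloride, then carry out an intramolecular Kulinkovich-type hydroxycyclopropanation of the homoallyl ester (Ti(Oi-Pr)4, c-C5H9MgCl). Base-induced opening of the cyclopropanol at the CH2 carbon gives the α-methyl γ-hydroxy aryl ketone (hemiketal), which is reduced ionically with Et3SiH/BF3·OEt2.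

2. **Step 4, assembly and handling of the very ionisable O,S-acetal.**
   - Risks: disproportionation to the acetal and dithioacetal, or hydrolysis.
   - Fallback: reach the same radical from a non-ionisable carboxylate precursor. Perform a Rh2(OAc)4 O–H insertion of 3 into methyl 2-diazo-2-(3,4-dimethoxyphenyl)acetate, then saponify with LiOH and form the N-hydroxyphthalimide ester. A reductive decarboxylative 5-exo cyclisation (Hantzsch ester, blue light) then closes the ring.

3. **Step 6, cationic epimerisation.**
   - Risks: Friedel–Crafts capture of the C2 cation by the trimethoxyphenyl ring to give an aryltetralin, or E1 elimination and re-addition that scrambles C3.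
   - Fallback: epimerise through the radical instead of the cation. Reversible photocatalytic hydrogen-atom transfer at the benzylic α-oxy C2–H (decatungstate with a disulfide or thiol co-catalyst, 390 nm) drives the mixture to the same all-trans thermodynamic isomer without ionising the ring.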